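The route rests on disconnecting the aryl ketone bond C4–C4a, so that ring C is closed last onto an intact, fully substituted ring A. The key step is an intramolecular Friedel–Crafts acylation of an open-chain (S)-3-aryl-3-(aryloxy)propanoic acid, activated as its mixed trifluoroacetic anhydride; in one operation it forms C4–C4a and the chromanone ring without touching C2. It exploits ring A: C4a lies ortho to O1 and O5 and para to O7, and is the only free position next to O1 because C8 already carries the prenyl group. The precursor comes from Mitsunobu inversion of an (R)-aldol product with a 2-prenylphloroglucinol bis-MOM ether, itself made by an aromatic Claisen rearrangement.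

Key step: step 9

Remark: flavanone numbering of the target (O1, C2, C3, C4, C4a, C5 to C8, C8a; ring B primed) is used for all intermediates; the target is the (2S) enantiomer; 1-bromo-4-(methoxymethoxy)benzene, prenylboronic acid pinacol ester, 1-methoxy-1-(trimethylsilyloxy)ethene and tert-butyl 2-methylbut-3-en-2-yl carbonate are assumed to be purchasable.

Step 1
Reactants: 1 1-bromo-4-(methoxymethoxy)benzene
Product: 2 1-(methoxymethoxy)-4-(2-methylbut-3-en-2-yl)benzene
Conditions: prenylBpin (1.5 equiv), Pd(OAc)2 (2 mol%), 2-{bis[3,5-bis(trifluoromethyl)phenyl]phosphino}-3,6-dimethoxy-2',4',6'-triisopropylbiphenyl (4 mol%), K3PO4 (aq.), MeCN, 70 °C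
Reagents that add atoms: 3-methylbut-2-en-1-ylboronic acid pinacol ester, CC(C)=CCB1OC(C)(C)C(C)(C)O1
Why: γ-Selective allyl Suzuki–Miyaura coupling: SE2′ transmetalation of the prenylboronate puts palladium on the tertiary carbon, and the electron-poor biaryl phosphine should make C–C reductive elimination faster than σ–π–σ isomerisation, so the quaternary 1,1-dimethylallyl arene forms while the MOM ether is untouched.

Step 2
Reactants: 2 1-(methoxymethoxy)-4-(2-methylbut-3-en-2-yl)benzene
Product: 4 2-(methoxymethoxy)-5-(2-methylbut-3-en-2-yl)benzaldehyde, via aryllithium 3 (not isolated)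
Conditions: n-BuLi, TMEDA, Et2O, 0 °C; DMF, −78 °C to rt; then H2O
Reagents that add atoms: N,N-dimethylformamide, CN(C)C=O
Why: Directed ortho-metalation followed by formylation: the MOM ether directs n-BuLi to the ortho C–H (both ortho positions are equivalent and the side chain has no allylic hydrogen), and aryllithium 3 adds to DMF to release the aldehyde on aqueous work-up.

Step 3
Reactants: 4 2-(methoxymethoxy)-5-(2-methylbut-3-en-2-yl)benzaldehyde
Product: 6 methyl (3R)-3-hydroxy-3-[2-(methoxymethoxy)-5-(2-methylbut-3-en-2-yl)phenyl]propanoate, via silyl ether 5 (not isolated)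
Conditions: CH2=C(OMe)OSiMe3, Ti(OiPr)4 (2 mol%), single-enantiomer 2-[(3-bromo-5-tert-butyl-2-hydroxybenzylidene)amino]-2'-hydroxy-1,1'-binaphthyl (2 mol%), 3,5-di-tert-butylsalicylic acid (2 mol%), Et2O, 0 °C; then citric acid (cat.), MeOH, rt
Reagents that add atoms: 1-methoxy-1-(trimethylsilyloxy)ethene, C=C(OC)O[Si](C)(C)C
Why: Catalytic enantioselective Mukaiyama acetate aldol addition: the chiral titanium–Schiff base complex binds the aldehyde and blocks one face, the ligand antipode being chosen so that the ketene acetal adds to the Re face and sets the (R) carbinol centre, and mild acidic methanolysis frees the alcohol from silyl ether 5 without loss of the aryl MOM ether.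

Step 4
Reactants: 7 phloroglucinol (benzene-1,3,5-triol)
Product: 8 3,5-bis(methoxymethoxy)phenol
Conditions: MOMCl (2.0 equiv), iPr2NEt, THF, 0 °C to rt; chromatographic separation
Reagents that add atoms: chloromethyl methyl ether, COCCl
Why: Williamson-type O-alkylation with an α-chloro ether: the three hydroxyls of the triol are equivalent, so two equivalents of MOMCl give a statistical mixture from which the single possible bis-ether is separated by chromatography (mono-ether recycled).

Step 5
Reactants: 8 3,5-bis(methoxymethoxy)phenol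
Product: 9 1,3-bis(methoxymethoxy)-5-[(2-methylbut-3-en-2-yl)oxy]benzene
Conditions: tert-butyl 2-methylbut-3-en-2-yl carbonate, Pd(PPh3)4 (2 mol%), THF, 0 °C
Reagents that add atoms: tert-butyl 2-methylbut-3-en-2-yl carbonate, C=CC(C)(C)OC(=O)OC(C)(C)C
Why: Tsuji–Trost O-allylation: zerovalent palladium ionises the tertiary allylic carbonate (loss of CO2 and tert-butoxide) to a 1,1-dimethylallyl palladium cation that the phenoxide attacks at the more substituted terminus, the kinetic tertiary ether being preserved at low temperature.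

Step 6
Reactants: 9 1,3-bis(methoxymethoxy)-5-[(2-methylbut-3-en-2-yl)oxy]benzene
Product: 11 3,5-bis(methoxymethoxy)-2-(3-methylbut-2-en-1-yl)phenol, via cyclohexadienone 10 (not isolated)
Conditions: N,N-diethylaniline, 130 °C
Reagents that add atoms: none
Why: Aromatic Claisen rearrangement: the [3,3] shift transposes the allyl unit, so the tertiary ether delivers a linear prenyl group to an ortho carbon (the two are equivalent by symmetry) and dienone 10 tautomerises to the phenol, whose hydroxyl thus sits next to the prenyl group.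

Step 7
Reactants: 6 methyl (3R)-3-hydroxy-3-[2-(methoxymethoxy)-5-(2-methylbut-3-en-2-yl)phenyl]propanoate; 11 3,5-bis(methoxymethoxy)-2-(3-methylbut-2-en-1-yl)phenol
Product: 12 methyl (3S)-3-[3,5-bis(methoxymethoxy)-2-(3-methylbut-2-en-1-yl)phenoxy]-3-[2-(methoxymethoxy)-5-(2-methylbut-3-en-2-yl)phenyl]propanoate
Conditions: PPh3, DIAD, toluene, −20 °C to rt
Reagents that add atoms: none
Why: Mitsunobu etherification: the alcohol of 6 is activated as an alkoxyphosphonium ion and displaced by the phenoxide of 11 in an SN2 process, so the benzylic centre is inverted from (R) to (S), the configuration of C2 in the target.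

Step 8
Reactants: 12 methyl (3S)-3-[3,5-bis(methoxymethoxy)-2-(3-methylbut-2-en-1-yl)phenoxy]-3-[2-(methoxymethoxy)-5-(2-methylbut-3-en-2-yl)phenyl]propanoate
Product: 13 (3S)-3-[3,5-bis(methoxymethoxy)-2-(3-methylbut-2-en-1-yl)phenoxy]-3-[2-(methoxymethoxy)-5-(2-methylbut-3-en-2-yl)phenyl]propanoic acid
Conditions: LiOH·H2O, THF/H2O, 0 °C to rt; then 1 M HCl to pH 4, 0 °C
Reagents that add atoms: lithium hydroxide, [Li+].[OH-]
Why: Saponification of the methyl ester: hydroxide adds to the ester carbonyl at low temperature faster than it removes the weakly acidic α-hydrogen, so the β-aryloxy group is not eliminated and the stereocentre, which is not involved, is retained.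

Step 9
Reactants: 13 (3S)-3-[3,5-bis(methoxymethoxy)-2-(3-methylbut-2-en-1-yl)phenoxy]-3-[2-(methoxymethoxy)-5-(2-methylbut-3-en-2-yl)phenyl]propanoic acid
Product: 15 (2S)-5,7-bis(methoxymethoxy)-2-[2-(methoxymethoxy)-5-(2-methylbut-3-en-2-yl)phenyl]-8-(3-methylbut-2-en-1-yl)-2,3-dihydro-4H-chromen-4-one, via mixed anhydride 14 (not isolated)
Conditions: TFAA (1.5 equiv), 2,6-di-tert-butyl-4-methylpyridine, CH2Cl2, −20 to 0 °C
Reagents that add atoms: none
Why: Intramolecular Friedel–Crafts acylation: TFAA converts the acid into mixed trifluoroacetic anhydride 14, whose acyl carbon (C4) is attacked by C4a of ring A, and loss of trifluoroacetate and a proton rearomatises the ring to the aryl ketone. The closest known reaction type is the anhydride-mediated cyclisation of 3-aryloxypropanoic acids to chroman-4-ones. Ring C (O1–C2–C3–C4–C4a–C8a) closes in a 6-exo-trig mode, the arene bond C4a–C8a being endocyclic and the C4=O bond exocyclic. No new stereocentre is formed; C2, set in steps 3 and 7, is a spectator, and the buffered, low-temperature conditions are chosen to keep the benzylic C2–O1 bond, the MOM ethers and both alkenes intact. The step needs regioselectivity for C4a, which the substrate secures: C8, the other carbon ortho to O1, already carries the prenyl group, C6 cannot be reached by the three-atom tether, and C4a (ortho to O1 and O5, para to O7) is far more nucleophilic than ring B or the prenyl alkene.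

Step 10
Reactants: 15 (2S)-5,7-bis(methoxymethoxy)-2-[2-(methoxymethoxy)-5-(2-methylbut-3-en-2-yl)phenyl]-8-(3-methylbut-2-en-1-yl)-2,3-dihydro-4H-chromen-4-one
Product: 16 (2S)-5,7-dihydroxy-2-[2-hydroxy-5-(2-methylbut-3-en-2-yl)phenyl]-8-(3-methylbut-2-en-1-yl)-2,3-dihydro-4H-chromen-4-one (CID51040684)
Conditions: 3 M HCl (aq.), MeOH, 40 °C
Reagents that add atoms: none
Why: Acid-catalysed methanolysis of the three MOM acetals (transacetalisation to dimethoxymethane): the aryl MOM ethers should cleave under conditions mild enough to leave the prenyl and 1,1-dimethylallyl alkenes unhydrated and uncyclised, and the absence of base avoids retro-oxa-Michael opening, so C2 stays (S).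

Compound list
1 | 1-bromo-4-(methoxymethoxy)benzene | COCOc1ccc(Br)cc1 | starting material
2 | 1-(methoxymethoxy)-4-(2-methylbut-3-en-2-yl)benzene | C=CC(C)(C)c1ccc(OCOC)cc1 | intermediate
3 | [2-(methoxymethoxy)-5-(2-methylbut-3-en-2-yl)phenyl]lithium (not isolated) | [Li]c1cc(C(C)(C)C=C)ccc1OCOC | intermediate
4 | 2-(methoxymethoxy)-5-(2-methylbut-3-en-2-yl)benzaldehyde | O=Cc1cc(C(C)(C)C=C)ccc1OCOC | intermediate
5 | methyl (3R)-3-[2-(methoxymethoxy)-5-(2-methylbut-3-en-2-yl)phenyl]-3-(trimethylsilyloxy)propanoate (not isolated) | COC(=O)C[C@@H](O[Si](C)(C)C)c1cc(C(C)(C)C=C)ccc1OCOC | intermediate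
6 | methyl (3R)-3-hydroxy-3-[2-(methoxymethoxy)-5-(2-methylbut-3-en-2-yl)phenyl]propanoate | COC(=O)C[C@@H](O)c1cc(C(C)(C)C=C)ccc1OCOC | intermediate
7 | phloroglucinol (benzene-1,3,5-triol) | Oc1cc(O)cc(O)c1 | starting material
8 | 3,5-bis(methoxymethoxy)phenol | COCOc1cc(O)cc(OCOC)c1 | intermediate
9 | 1,3-bis(methoxymethoxy)-5-[(2-methylbut-3-en-2-yl)oxy]benzene | COCOc1cc(OCOC)cc(OC(C)(C)C=C)c1 | intermediate
10 | 3,5-bis(methoxymethoxy)-6-(3-methylbut-2-en-1-yl)cyclohexa-2,4-dien-1-one (not isolated) | O=C1C=C(OCOC)C=C(OCOC)C1CC=C(C)C | intermediate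
11 | 3,5-bis(methoxymethoxy)-2-(3-methylbut-2-en-1-yl)phenol | COCOc1cc(O)c(CC=C(C)C)c(OCOC)c1 | intermediate
12 | methyl (3S)-3-[3,5-bis(methoxymethoxy)-2-(3-methylbut-2-en-1-yl)phenoxy]-3-[2-(methoxymethoxy)-5-(2-methylbut-3-en-2-yl)phenyl]propanoate | COC(=O)C[C@H](Oc1cc(OCOC)cc(OCOC)c1CC=C(C)C)c1cc(C(C)(C)C=C)ccc1OCOC | intermediate
13 | (3S)-3-[3,5-bis(methoxymethoxy)-2-(3-methylbut-2-en-1-yl)phenoxy]-3-[2-(methoxymethoxy)-5-(2-methylbut-3-en-2-yl)phenyl]propanoic acid | OC(=O)C[C@H](Oc1cc(OCOC)cc(OCOC)c1CC=C(C)C)c1cc(C(C)(C)C=C)ccc1OCOC | intermediate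
14 | mixed anhydride of acid 13 with trifluoroacetic acid, (3S) (not isolated) | O=C(OC(=O)C[C@H](Oc1cc(OCOC)cc(OCOC)c1CC=C(C)C)c1cc(C(C)(C)C=C)ccc1OCOC)C(F)(F)F | intermediate
15 | (2S)-5,7-bis(methoxymethoxy)-2-[2-(methoxymethoxy)-5-(2-methylbut-3-en-2-yl)phenyl]-8-(3-methylbut-2-en-1-yl)-2,3-dihydro-4H-chromen-4-one | C=CC(C)(C)c1ccc(OCOC)c([C@@H]2CC(=O)c3c(OCOC)cc(OCOC)c(CC=C(C)C)c3O2)c1 | intermediate
16 | (2S)-5,7-dihydroxy-2-[2-hydroxy-5-(2-methylbut-3-en-2-yl)phenyl]-8-(3-methylbut-2-en-1-yl)-2,3-dihydro-4H-chromen-4-one | C=CC(C)(C)c1ccc(O)c([C@@H]2CC(=O)c3c(O)cc(O)c(CC=C(C)C)c3O2)c1 | target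

Total step count: 10.
Longest linear sequence: 7 steps (steps 1, 2, 3, 7, 8, 9, 10 from 1; the branch of steps 4 to 6 from 7 joins at step 7 and is equally long).

Steps most likely to fail

Step 9 (key step). The process at risk is acid-triggered decomposition around ring A: loss of the O7 MOM group under the trifluoroacetic acid set free, followed by cyclisation of the C8 prenyl chain onto O7, in competition with acylation. The fallback closes ring C on a prenyl-free ring A and brings in the C8 prenyl group afterwards; it sets out from 6 (with phenol 8) and comes back to the route at 16. Mitsunobu coupling of 6 with 8 (PPh3, DIAD, toluene) should give methyl (3S)-3-[3,5-bis(methoxymethoxy)phenoxy]-3-[2-(methoxymethoxy)-5-(2-methylbut-3-en-2-yl)phenyl]propanoate F1. Saponification (LiOH, THF/H2O) gives (3S)-3-[3,5-bis(methoxymethoxy)phenoxy]-3-[2-(methoxymethoxy)-5-(2-methylbut-3-en-2-yl)phenyl]propanoic acid F2. Friedel–Crafts closure as in step 9, now at either of two equivalent ortho carbons and without an acid-sensitive ortho-prenyl group, gives (2S)-5,7-bis(methoxymethoxy)-2-[2-(methoxymethoxy)-5-(2-methylbut-3-en-2-yl)phenyl]-2,3-dihydro-4H-chromen-4-one F3. The peri MOM group on O5, activated by the C4 carbonyl, is removed selectively (0.5 M HCl, MeOH, 0 °C) to give (2S)-5-hydroxy-7-(methoxymethoxy)-2-[2-(methoxymethoxy)-5-(2-methylbut-3-en-2-yl)phenyl]-2,3-dihydro-4H-chromen-4-one F4. Mitsunobu O-prenylation (3-methylbut-2-en-1-ol, PPh3, DIAD, THF) gives (2S)-7-(methoxymethoxy)-2-[2-(methoxymethoxy)-5-(2-methylbut-3-en-2-yl)phenyl]-5-[(3-methylbut-2-en-1-yl)oxy]-2,3-dihydro-4H-chromen-4-one F5. A Claisen–Cope sequence catalysed by Eu(fod)3 (CHCl3, 60 °C) should carry the prenyl group from O5 by way of C6 to C8 and give (2S)-5-hydroxy-7-(methoxymethoxy)-2-[2-(methoxymethoxy)-5-(2-methylbut-3-en-2-yl)phenyl]-8-(3-methylbut-2-en-1-yl)-2,3-dihydro-4H-chromen-4-one F6. Acidic methanolysis as in step 10 then gives 16.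

Step 7. The process at risk is dehydration of the activated β-hydroxy ester to the cinnamate (elimination through the acidic ester α-hydrogens) instead of substitution by the hindered, ortho-substituted phenoxide. The fallback carries C4 at the alcohol oxidation level through the etherification; it sets out from 6 and comes back to the route at 13. Reduction of 6 (LiBH4, THF, 0 °C to rt) gives (1R)-1-[2-(methoxymethoxy)-5-(2-methylbut-3-en-2-yl)phenyl]propane-1,3-diol F7. Selective silylation of the primary hydroxyl (TBSCl, imidazole, CH2Cl2, 0 °C) gives (1R)-3-[(tert-butyldimethylsilyl)oxy]-1-[2-(methoxymethoxy)-5-(2-methylbut-3-en-2-yl)phenyl]propan-1-ol F8. Mitsunobu coupling with 11 (PPh3, DIAD, toluene), now free of any acidic α-hydrogen, gives with inversion tert-butyl{(3S)-3-[3,5-bis(methoxymethoxy)-2-(3-methylbut-2-en-1-yl)phenoxy]-3-[2-(methoxymethoxy)-5-(2-methylbut-3-en-2-yl)phenyl]propoxy}dimethylsilane F9. Desilylation (Bu4NF, AcOH, THF) gives (3S)-3-[3,5-bis(methoxymethoxy)-2-(3-methylbut-2-en-1-yl)phenoxy]-3-[2-(methoxymethoxy)-5-(2-methylbut-3-en-2-yl)phenyl]propan-1-ol F10. Oxidation of the primary alcohol to the acid (TEMPO cat., PhI(OAc)2, MeCN/H2O, rt) gives 13.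

Step 1. The process at risk is σ–π–σ isomerisation of the allylpalladium intermediate ahead of reductive elimination, which would give the linear prenyl arene in place of the quaternary benzylic carbon. The fallback builds that carbon by enolate arylation; it sets out from 1 and comes back to the route at 2. Palladium-catalysed α-arylation of methyl isobutyrate with 1 (LiNCy2, Pd(dba)2, P(t-Bu)3, toluene, rt) gives methyl 2-[4-(methoxymethoxy)phenyl]-2-methylpropanoate F11. Partial reduction (DIBAL-H, CH2Cl2, −78 °C) gives 2-[4-(methoxymethoxy)phenyl]-2-methylpropanal F12. Wittig methylenation (Ph3PCH3Br, KOtBu, THF, 0 °C to rt) gives 2.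

Further compounds
F1 | step 9 | methyl (3S)-3-[3,5-bis(methoxymethoxy)phenoxy]-3-[2-(methoxymethoxy)-5-(2-methylbut-3-en-2-yl)phenyl]propanoate | COC(=O)C[C@H](Oc1cc(OCOC)cc(OCOC)c1)c1cc(C(C)(C)C=C)ccc1OCOC
F2 | step 9 | (3S)-3-[3,5-bis(methoxymethoxy)phenoxy]-3-[2-(methoxymethoxy)-5-(2-methylbut-3-en-2-yl)phenyl]propanoic acid | OC(=O)C[C@H](Oc1cc(OCOC)cc(OCOC)c1)c1cc(C(C)(C)C=C)ccc1OCOC
F3 | step 9 | (2S)-5,7-bis(methoxymethoxy)-2-[2-(methoxymethoxy)-5-(2-methylbut-3-en-2-yl)phenyl]-2,3-dihydro-4H-chromen-4-one | C=CC(C)(C)c1ccc(OCOC)c([C@@H]2CC(=O)c3c(OCOC)cc(OCOC)cc3O2)c1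
F4 | step 9 | (2S)-5-hydroxy-7-(methoxymethoxy)-2-[2-(methoxymethoxy)-5-(2-methylbut-3-en-2-yl)phenyl]-2,3-dihydro-4H-chromen-4-one | C=CC(C)(C)c1ccc(OCOC)c([C@@H]2CC(=O)c3c(O)cc(OCOC)cc3O2)c1
F5 | step 9 | (2S)-7-(methoxymethoxy)-2-[2-(methoxymethoxy)-5-(2-methylbut-3-en-2-yl)phenyl]-5-[(3-methylbut-2-en-1-yl)oxy]-2,3-dihydro-4H-chromen-4-one | C=CC(C)(C)c1ccc(OCOC)c([C@@H]2CC(=O)c3c(OCC=C(C)C)cc(OCOC)cc3O2)c1
F6 | step 9 | (2S)-5-hydroxy-7-(methoxymethoxy)-2-[2-(methoxymethoxy)-5-(2-methylbut-3-en-2-yl)phenyl]-8-(3-methylbut-2-en-1-yl)-2,3-dihydro-4H-chromen-4-one | C=CC(C)(C)c1ccc(OCOC)c([C@@H]2CC(=O)c3c(O)cc(OCOC)c(CC=C(C)C)c3O2)c1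
F7 | step 7 | (1R)-1-[2-(methoxymethoxy)-5-(2-methylbut-3-en-2-yl)phenyl]propane-1,3-diol | OCC[C@@H](O)c1cc(C(C)(C)C=C)ccc1OCOC
F8 | step 7 | (1R)-3-[(tert-butyldimethylsilyl)oxy]-1-[2-(methoxymethoxy)-5-(2-methylbut-3-en-2-yl)phenyl]propan-1-ol | CC(C)(C)[Si](C)(C)OCC[C@@H](O)c1cc(C(C)(C)C=C)ccc1OCOC
F9 | step 7 | tert-butyl{(3S)-3-[3,5-bis(methoxymethoxy)-2-(3-methylbut-2-en-1-yl)phenoxy]-3-[2-(methoxymethoxy)-5-(2-methylbut-3-en-2-yl)phenyl]propoxy}dimethylsilane | CC(C)(C)[Si](C)(C)OCC[C@H](Oc1cc(OCOC)cc(OCOC)c1CC=C(C)C)c1cc(C(C)(C)C=C)ccc1OCOC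
F10 | step 7 | (3S)-3-[3,5-bis(methoxymethoxy)-2-(3-methylbut-2-en-1-yl)phenoxy]-3-[2-(methoxymethoxy)-5-(2-methylbut-3-en-2-yl)phenyl]propan-1-ol | OCC[C@H](Oc1cc(OCOC)cc(OCOC)c1CC=C(C)C)c1cc(C(C)(C)C=C)ccc1OCOC
F11 | step 1 | methyl 2-[4-(methoxymethoxy)phenyl]-2-methylpropanoate | COCOc1ccc(cc1)C(C)(C)C(=O)OC
F12 | step 1 | 2-[4-(methoxymethoxy)phenyl]-2-methylpropanal | COCOc1ccc(cc1)C(C)(C)C=O
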